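## Retrosynthetic overview

1. The C3 hydroxyl is added last (Rubottom α′-hydroxylation); the C6 ester is cut to a bicyclic dienone alcohol and (2E,4E,6S)-6-hydroxy-6-methylocta-2,4-dienoic acid.
2. The dienone alcohol comes from hydrogenation of a 5-methylidene tetraenone (this sets the C5 methyl).
3. The tetraenone comes from a palladium-catalysed dearomative para-cyclisation of a 4-methylphenol carrying a (Z)-dienyl bromide chain. This forms C4a–C5, the quaternary centre and ring A; ring B is the former phenol ring.
4. The phenol comes from 3-bromo-4-methylphenol by Sonogashira coupling, asymmetric alkynylation of 2-bromoacrolein and Z-selective semihydrogenation.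
5. The acid comes from 2-methylfuran by oxidative ring opening/Wittig, asymmetric ethylation of the methyl ketone and saponification.

Assumption: 2-bromoacrolein is prepared from acrolein rather than bought. Core locants follow naphthalen-2(3H)-one numbering (C2 carbonyl, C3 carbinol, C4a quaternary carbon, C5 methyl-bearing carbon, C6 acyloxy carbon).

## Route

Step 1
Reactants: 1 acrolein
Product: 3 2-bromoacrolein (2-bromoprop-2-enal), via 2,3-dibromopropanal 2 (not isolated)
Conditions: Br2, CH2Cl2, −78 °C; then Et3N, −78 → 0 °C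
Reagents that add atoms: bromine, BrBr
Why: Electrophilic bromination of the enal C=C followed by amine-mediated dehydrobromination (loss of the acidic α-hydrogen and the β-bromide) gives the α-bromo enal; no stereocentre is formed.

Step 2
Reactants: 4 3-bromo-4-methylphenol; 5 trimethylsilylacetylene
Product: 7 3-ethynyl-4-methylphenol, via 4-methyl-3-[(trimethylsilyl)ethynyl]phenol 6 (not isolated)
Conditions: PdCl2(PPh3)2 (3 mol %), CuI (5 mol %), Et3N, DMF, 80 °C; then K2CO3, MeOH, rt
Reagents that add atoms: none
Why: Sonogashira coupling of the aryl bromide tolerates the free phenol, and methanolysis of the C–Si bond in the same pot frees the terminal alkyne.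

Step 3
Reactants: 7 3-ethynyl-4-methylphenol; 3 2-bromoacrolein (1.5 equiv)
Product: 8 3-[(3S)-4-bromo-3-hydroxypent-4-en-1-yn-1-yl]-4-methylphenol
Conditions: ZnMe2 (3 equiv), ProPhenol ligand (10 mol %, enantiomer that directs Si-face attack), Ph3P=O (20 mol %), toluene, 0 °C; aq NH4Cl
Reagents that add atoms: none
Why: Zinc–ProPhenol catalysed enantioselective alkynylation of an α-substituted enal; the alkynylzinc (the phenol is masked in situ as its zinc phenoxide) is delivered to the Si face of the aldehyde, which sets C6 as S.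

Step 4
Reactants: 8 3-[(3S)-4-bromo-3-hydroxypent-4-en-1-yn-1-yl]-4-methylphenol
Product: 9 3-[(1Z,3S)-4-bromo-3-hydroxypenta-1,4-dien-1-yl]-4-methylphenol
Conditions: H2 (1 atm), Pd/CaCO3 poisoned with Pb(OAc)2 (Lindlar catalyst), quinoline, EtOAc, 0 °C → rt
Reagents that add atoms: none
Why: Lindlar semihydrogenation adds H2 syn to the aryl alkyne to give the Z-alkene needed for ring closure; the poisoned catalyst leaves the bromoalkene and the carbinol untouched.

Step 5
Reactants: 9 3-[(1Z,3S)-4-bromo-3-hydroxypenta-1,4-dien-1-yl]-4-methylphenol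
Product: 10 (4aS,6S)-6-hydroxy-4a-methyl-5-methylidene-5,6-dihydronaphthalen-2(4aH)-one
Conditions: [Pd(cinnamyl)Cl]2 (2.5 mol %), P-chiral monophosphine AntPhos (6 mol %, enantiomer matched for 4aS), K2CO3 (1.5 equiv), toluene, 90 °C
Reagents that add atoms: none
Why: Proposed new method: zerovalent palladium inserts into the alkenyl C–Br bond, the carbonate-generated phenoxide attacks the alkenyl palladium (divalent) centre through its para carbon C4a, and C–C reductive elimination closes ring A and breaks the aromaticity of ring B, the para methyl blocking re-aromatisation; the closest known reaction type is the palladium-catalysed enantioselective arylative dearomative cyclisation of 3-(2-haloarylethyl)-4-alkylphenols to 4a-alkyl phenanthrenones, extended here to an alkenyl bromide, and the P-chiral ligand sets the quaternary centre so that the C4a methyl is cis to the C6 hydroxyl (4aS).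

Step 6
Reactants: 10 (4aS,6S)-6-hydroxy-4a-methyl-5-methylidene-5,6-dihydronaphthalen-2(4aH)-one
Product: 11 (4aR,5R,6S)-6-hydroxy-4a,5-dimethyl-4,4a,5,6-tetrahydronaphthalen-2(3H)-one
Conditions: H2 (1 atm), RhCl(PPh3)3 (10 mol %), benzene, rt, stopped after 2 equiv H2
Reagents that add atoms: none
Why: Chemoselective homogeneous hydrogenation reduces the disubstituted cross-conjugated C3=C4 bond (as in steroidal 1,4-dien-3-ones) and the 1,1-disubstituted exocyclic alkene while the trisubstituted C1=C8a and the conjugated ring C7=C8 bonds react more slowly; H2 adds to the methylidene from the face opposite the axial C4a methyl and the C6 hydroxyl, which sets C5 as R with the methyl cis to both.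

Step 7
Reactants: 12 2-methylfuran; 13 methyl (triphenylphosphoranylidene)acetate
Product: 16 methyl (2E,4E)-6-oxohepta-2,4-dienoate, via (Z)-4-oxopent-2-enal 14 (not isolated), via (E)-4-oxopent-2-enal 15 (not isolated)
Conditions: NBS, NaHCO3, acetone/H2O (10:1), −20 °C; pyridine, rt; then 13, rt
Reagents that add atoms: water, O
Why: Oxidative ring opening of the furan (bromonium/water addition and collapse to the cis-enedicarbonyl) breaks its aromaticity, pyridine isomerises the Z-enal to the E-enal, and the stabilised Wittig ylide reacts only at the aldehyde with E selectivity.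

Step 8
Reactants: 16 methyl (2E,4E)-6-oxohepta-2,4-dienoate
Product: 17 methyl (2E,4E,6S)-6-hydroxy-6-methylocta-2,4-dienoate
Conditions: ZnEt2 (3 equiv), Ti(OiPr)4 (1.2 equiv), trans-cyclohexane-1,2-diamine bis(hydroxycamphorsulfonamide) ligand (10 mol %, enantiomer that directs Si-face attack), toluene/hexane, rt; aq NH4Cl
Reagents that add atoms: diethylzinc, CC[Zn]CC
Why: Titanium-promoted catalytic asymmetric 1,2-addition of diethylzinc to an alkenyl methyl ketone (copper-free, so no conjugate addition; the ester is untouched); ethyl transfer to the Si face, discriminating dienyl from methyl, sets the tertiary carbinol as S.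

Step 9
Reactants: 17 methyl (2E,4E,6S)-6-hydroxy-6-methylocta-2,4-dienoate
Product: 18 (2E,4E,6S)-6-hydroxy-6-methylocta-2,4-dienoic acid
Conditions: LiOH, THF/H2O, 0 °C → rt; then 1 M HCl to pH 4, 0 °C
Reagents that add atoms: lithium hydroxide, [Li+].[OH-]
Why: Saponification of the methyl ester leaves the base-stable tertiary carbinol and the diene geometry intact, and the mild cold acidification avoids ionising the tertiary allylic alcohol.

Step 10
Reactants: 18 (2E,4E,6S)-6-hydroxy-6-methylocta-2,4-dienoic acid; 11 (4aR,5R,6S)-6-hydroxy-4a,5-dimethyl-4,4a,5,6-tetrahydronaphthalen-2(3H)-one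
Product: 20 (4aR,5R,6S)-4a,5-dimethyl-2-oxo-2,3,4,4a,5,6-hexahydronaphthalen-6-yl (2E,4E,6S)-6-hydroxy-6-methylocta-2,4-dienoate, via mixed anhydride 19 (not isolated)
Conditions: 2,4,6-trichlorobenzoyl chloride, Et3N, toluene, rt; then 11, DMAP, toluene, rt → 40 °C
Reagents that add atoms: none
Why: Yamaguchi esterification acylates the hindered secondary C6 alcohol at the less hindered dienoyl carbonyl of the mixed anhydride with retention at C6, and the tertiary side-chain hydroxyl is too hindered to react.

Step 11
Reactants: 20 (4aR,5R,6S)-4a,5-dimethyl-2-oxo-2,3,4,4a,5,6-hexahydronaphthalen-6-yl (2E,4E,6S)-6-hydroxy-6-methylocta-2,4-dienoate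
Product: 23 CNP0260852.4, (3R,4aR,5R,6S)-3-hydroxy-4a,5-dimethyl-2-oxo-2,3,4,4a,5,6-hexahydronaphthalen-6-yl (2E,4E,6S)-6-hydroxy-6-methylocta-2,4-dienoate, via bis(trimethylsilyl) dienol ether 21 (not isolated), via silyloxy epoxide 22 (not isolated)
Conditions: LiN(SiMe3)2 (2.3 equiv), Me3SiCl (2.5 equiv), THF, −78 °C; DMDO, acetone/CH2Cl2, −78 °C; aq citric acid, THF, 0 °C
Reagents that add atoms: dimethyldioxirane, CC1(C)OO1
Why: Rubottom oxidation: kinetic α′-deprotonation with in situ silylation gives the cross-conjugated silyl enol ether (and masks the tertiary hydroxyl), the dioxirane epoxidises this most electron-rich alkene from the face opposite the axial C4a methyl, and acid hydrolysis gives the equatorial (3R) α-hydroxy ketone.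

## Compound list

1 | acrolein | C=CC=O | starting material
2 | 2,3-dibromopropanal | O=CC(Br)CBr | intermediate (not isolated)
3 | 2-bromoacrolein | C=C(Br)C=O | intermediate
4 | 3-bromo-4-methylphenol | Cc1ccc(O)cc1Br | starting material
5 | trimethylsilylacetylene | C#C[Si](C)(C)C | starting material
6 | 4-methyl-3-[(trimethylsilyl)ethynyl]phenol | Cc1ccc(O)cc1C#C[Si](C)(C)C | intermediate (not isolated)
7 | 3-ethynyl-4-methylphenol | Cc1ccc(O)cc1C#C | intermediate
8 | 3-[(3S)-4-bromo-3-hydroxypent-4-en-1-yn-1-yl]-4-methylphenol | Cc1ccc(O)cc1C#C[C@H](O)C(Br)=C | intermediate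
9 | 3-[(1Z,3S)-4-bromo-3-hydroxypenta-1,4-dien-1-yl]-4-methylphenol | Cc1ccc(O)cc1/C=C\[C@H](O)C(Br)=C | intermediate
10 | (4aS,6S)-6-hydroxy-4a-methyl-5-methylidene-5,6-dihydronaphthalen-2(4aH)-one | O[C@H]1C=CC2=CC(=O)C=C[C@]2(C)C1=C | intermediate
11 | (4aR,5R,6S)-6-hydroxy-4a,5-dimethyl-4,4a,5,6-tetrahydronaphthalen-2(3H)-one | O[C@H]1C=CC2=CC(=O)CC[C@]2(C)[C@H]1C | intermediate
12 | 2-methylfuran | Cc1ccco1 | starting material
13 | methyl (triphenylphosphoranylidene)acetate | COC(=O)C=P(c1ccccc1)(c1ccccc1)c1ccccc1 | starting material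
14 | (Z)-4-oxopent-2-enal | CC(=O)/C=C\C=O | intermediate (not isolated)
15 | (E)-4-oxopent-2-enal | CC(=O)/C=C/C=O | intermediate (not isolated)
16 | methyl (2E,4E)-6-oxohepta-2,4-dienoate | COC(=O)/C=C/C=C/C(C)=O | intermediate
17 | methyl (2E,4E,6S)-6-hydroxy-6-methylocta-2,4-dienoate | CC[C@](C)(O)/C=C/C=C/C(=O)OC | intermediate
18 | (2E,4E,6S)-6-hydroxy-6-methylocta-2,4-dienoic acid | CC[C@](C)(O)/C=C/C=C/C(=O)O | intermediate
19 | (2E,4E,6S)-6-hydroxy-6-methylocta-2,4-dienoic 2,4,6-trichlorobenzoic anhydride | CC[C@](C)(O)/C=C/C=C/C(=O)OC(=O)c1c(Cl)cc(Cl)cc1Cl | intermediate (not isolated)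
20 | (4aR,5R,6S)-4a,5-dimethyl-2-oxo-2,3,4,4a,5,6-hexahydronaphthalen-6-yl (2E,4E,6S)-6-hydroxy-6-methylocta-2,4-dienoate | CC[C@](C)(O)/C=C/C=C/C(=O)O[C@H]1C=CC2=CC(=O)CC[C@]2(C)[C@H]1C | intermediate
21 | C2 trimethylsilyl dienol ether of 20 with the side-chain hydroxyl as its trimethylsilyl ether | CC[C@](C)(O[Si](C)(C)C)/C=C/C=C/C(=O)O[C@H]1C=CC2=CC(O[Si](C)(C)C)=CC[C@]2(C)[C@H]1C | intermediate (not isolated)
22 | 2,3-epoxide of 21 (2-trimethylsilyloxy oxirane, oxygen on the face opposite the C4a methyl) | CC[C@](C)(O[Si](C)(C)C)/C=C/C=C/C(=O)O[C@H]1C=CC2=C[C@]3(O[Si](C)(C)C)O[C@@H]3C[C@]2(C)[C@H]1C | intermediate (not isolated)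
23 | CNP0260852.4, (3R,4aR,5R,6S)-3-hydroxy-4a,5-dimethyl-2-oxo-2,3,4,4a,5,6-hexahydronaphthalen-6-yl (2E,4E,6S)-6-hydroxy-6-methylocta-2,4-dienoate | CC[C@](C)(O)/C=C/C=C/C(=O)O[C@H]1C=CC2=CC(=O)[C@H](O)C[C@]2(C)[C@H]1C | target

## Step count and risks

Total steps: 11. Longest linear sequence: 7 steps (steps 2, 3, 4, 5, 6, 10, 11 from 3-bromo-4-methylphenol).

**Step 5 (dearomative cyclisation).** The risks are attack at the free ortho carbon, interference by the free C6 hydroxyl, and a substrate bias against the cis C4a-methyl/C6-hydroxyl relationship (1,3-syn) that the ligand must override.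

**Step 6 (selective hydrogenation).** The conjugated ring C7=C8 bond may be reduced at a rate similar to the hindered exocyclic methylidene. The fallback is to over-reduce and then re-oxidise. It sets out from 10: hydrogenation with RhCl(PPh3)3 under 3 atm H2 until 3 equiv are taken up gives the saturated-ring enone (4aR,5R,6S)-6-hydroxy-4a,5-dimethyl-4,4a,5,6,7,8-hexahydronaphthalen-2(3H)-one F1 (the trisubstituted C1=C8a bond is inert). Chloranil in refluxing tert-butanol then dehydrogenates the enone through its dienol to the linear dienone, returning to the route at 11.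

**Step 3 (asymmetric alkynylation).** The unprotected phenol and the very electrophilic, polymerisation-prone 2-bromoacrolein may erode yield or ee. The fallback separates C–C bond formation from stereocontrol. It sets out from 7: EtMgBr (2.2 equiv, THF) forms the magnesium phenoxide/acetylide, and addition of 3 at −78 °C gives the racemic alcohol 3-(4-bromo-3-hydroxypent-4-en-1-yn-1-yl)-4-methylphenol F2. MnO2 in CH2Cl2 oxidises it to the ynone 2-bromo-5-(5-hydroxy-2-methylphenyl)pent-1-en-4-yn-3-one F3. CBS reduction (oxazaborolidine enantiomer giving the S alcohol, catecholborane, toluene, −78 °C; bromovinyl as the large group, alkynyl as the small group) returns to the route at 8.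

## Further compounds

F1 | step 6 | (4aR,5R,6S)-6-hydroxy-4a,5-dimethyl-4,4a,5,6,7,8-hexahydronaphthalen-2(3H)-one | O[C@H]1CCC2=CC(=O)CC[C@]2(C)[C@H]1C
F2 | step 3 | 3-(4-bromo-3-hydroxypent-4-en-1-yn-1-yl)-4-methylphenol (racemic) | Cc1ccc(O)cc1C#CC(O)C(Br)=C
F3 | step 3 | 2-bromo-5-(5-hydroxy-2-methylphenyl)pent-1-en-4-yn-3-one | Cc1ccc(O)cc1C#CC(=O)C(Br)=C
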